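**Plan**

1. Locants follow germacranolide numbering: ring C1–C10; C11, C12, C13 = lactone α-carbon, carbonyl, exocyclic CH2; C14 = CH3 on C10; C15 = CH2O on C4; TBS = tert-butyldimethylsilyl. Retrosynthetic cuts, in order: the two O–Si bonds; ring bond C2=C3 (ring-closing metathesis of an open-chain vinyl epoxide/1,3-diene); the ester C–O at C8; C11–C7 (lactone closure); the acrylate C12–O6 bond; both epoxides; then C3–C4, C5–C6 and C8–C9 of the chain.
2. Enabling feature: O6–C6, C7(–C11) and C8–O8 form a 1,3-dioxygenated array with the carbon branch on the middle atom. This is a 2,3-epoxy alcohol (C6–OH, 7,8-epoxide) opened at its proximal carbon. An acrylate on O6 holds C11 three atoms from C7, so the five-membered ring O6–C12–C11–C7–C6 can close 5-exo-tet; the epoxide oxygen stays behind as the C8 hydroxyl and C11=C13 is restored.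
3. Forward order: C8–C9 (allyl–vinyl Stille), C5–C6 (acetylide addition), C3–C4 (hydroalumination/iodination, Stille vinylation); both epoxides in one Sharpless operation; acrylate; lactone ring first; C8 ester; ten-membered ring last; desilylation.
4. Stereochemistry: D-(−)-DIPT Sharpless epoxidation sets C1/C10 by reagent control and C6/C7/C8 by kinetic resolution of the racemic C6 carbinol (erythro epoxy alcohol). The lactone closure inverts C7 and so gives the trans-fused lactone beside the 8R hydroxyl. C4=C5 geometry comes from trans-hydroalumination, C2=C3 (Z) from the ring closure, and the side-chain (Z) geometry from α-iodination of crotonaldehyde followed by retentive lithiation–carboxylation.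

Key step: step 12

Remark: 9, 11 and 12 are racemic at C6, their only stereocentre; step 8 resolves it, so 13 and every later compound is a single enantiomer.

**Route**

Step 1
Reactants: 1 3-methylbut-2-en-1-yl acetate (prenyl acetate)
Product: 2 (2E)-4-hydroxy-3-methylbut-2-en-1-yl acetate
Conditions: SeO2 (0.1 equiv), t-BuOOH (2 equiv), salicylic acid (0.1 equiv), CH2Cl2, rt
Reagents that add atoms: tert-butyl hydroperoxide, CC(C)(C)OO
Why: Allylic oxidation with catalytic SeO2 (ene reaction, then [2,3]-sigmatropic shift) should attack the (E)-methyl group of the trisubstituted alkene and give the (E)-allylic alcohol.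

Step 2
Reactants: 2 (2E)-4-hydroxy-3-methylbut-2-en-1-yl acetate
Product: 3 (2E)-4-bromo-3-methylbut-2-en-1-yl acetate
Conditions: CBr4, PPh3, CH2Cl2, 0 °C
Reagents that add atoms: carbon tetrabromide, BrC(Br)(Br)Br
Why: Appel bromination should convert the primary allylic alcohol into the bromide under neutral conditions without allylic transposition or loss of the acetate.

Step 3
Reactants: 3 (2E)-4-bromo-3-methylbut-2-en-1-yl acetate; 4 (2E)-3-(tributylstannyl)prop-2-en-1-ol
Product: 5 (2E,5E)-7-hydroxy-3-methylhepta-2,5-dien-1-yl acetate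
Conditions: Pd2(dba)3 (2.5 mol%), AsPh3 (10 mol%), THF, 45 °C
Reagents that add atoms: none
Why: Allyl–vinyl Stille coupling (oxidative addition of the allylic bromide to zerovalent palladium, transmetallation, reductive elimination at the less hindered C9 terminus) should form C8–C9 with both (E) geometries retained, the acetate ionising far more slowly than the bromide.

Step 4
Reactants: 5 (2E,5E)-7-hydroxy-3-methylhepta-2,5-dien-1-yl acetate
Product: 6 (2E,5E)-3-methyl-7-oxohepta-2,5-dien-1-yl acetate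
Conditions: MnO2 (activated, 15 equiv), CH2Cl2, rt
Reagents that add atoms: none
Why: Allylic oxidation with MnO2 should give the (E)-enal under neutral heterogeneous conditions that spare the acetate and avoid base-induced conjugation of the skipped diene.

Step 5
Reactants: 6 (2E,5E)-3-methyl-7-oxohepta-2,5-dien-1-yl acetate; 7 tert-butyldimethyl(prop-2-yn-1-yloxy)silane
Product: 9 rac-(2E,5E)-10-(TBSO)-7-hydroxy-3-methyldeca-2,5-dien-8-yn-1-yl acetate, via lithium acetylide 8 (not isolated)
Conditions: 7, n-BuLi, THF, −78 °C; then 6, −78 °C; NH4Cl quench at −78 °C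
Reagents that add atoms: none
Why: 1,2-Addition of a lithium acetylide to an enal at −78 °C should be faster than attack on the acetate or γ-deprotonation and forms C5–C6 as the racemic alkenyl alkynyl carbinol, whose C6 configuration is settled in step 8.

Step 6
Reactants: 9 rac-(2E,5E)-10-(TBSO)-7-hydroxy-3-methyldeca-2,5-dien-8-yn-1-yl acetate
Product: 11 rac-(2E,5E,8Z)-10-(TBSO)-9-iodo-3-methyldeca-2,5,8-triene-1,7-diol, via vinylalanate 10 (not isolated)
Conditions: NaAlH2(OCH2CH2OMe)2 (3 equiv), THF, 0 °C → rt; then I2, THF, −78 → 0 °C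
Reagents that add atoms: iodine, II
Why: Alkoxide-directed trans-hydroalumination of the propargylic alcohol should deliver hydride to C5 and aluminium to C4 in a five-membered alanate, and iodinolysis with retention gives the (Z)-iodoalkene that fixes the ring-cis C4=C5 geometry, while the same hydride cleaves the acetate and frees the C2 allylic alcohol.

Step 7
Reactants: 11 rac-(2E,5E,8Z)-10-(TBSO)-9-iodo-3-methyldeca-2,5,8-triene-1,7-diol
Product: 12 rac-(2E,5E,8E)-9-[(TBSO)methyl]-3-methylundeca-2,5,8,10-tetraene-1,7-diol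
Conditions: tributyl(vinyl)stannane (1.3 equiv), PdCl2(MeCN)2 (5 mol%), DMF, rt
Reagents that add atoms: tributyl(vinyl)stannane, C=C[Sn](CCCC)(CCCC)CCCC
Why: Stille coupling of the vinyl iodide should proceed with retention and install C3 with its terminal CH2 as a 2-substituted 1,3-diene, and this last palladium step is placed before any vinyl epoxide exists.

Step 8
Reactants: 12 rac-(2E,5E,8E)-9-[(TBSO)methyl]-3-methylundeca-2,5,8,10-tetraene-1,7-diol
Product: 13 (1R,2E)-3-[(TBSO)methyl]-1-[(2R,3R)-3-{[(2R,3R)-3-(hydroxymethyl)-2-methyloxiran-2-yl]methyl}oxiran-2-yl]penta-2,4-dien-1-ol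
Conditions: Ti(OiPr)4 (0.2 equiv), D-(−)-diisopropyl tartrate (0.28 equiv), t-BuOOH (1.6 equiv, anhydrous), 4 Å MS, CH2Cl2, −20 °C; stopped when the fast C6 enantiomer is consumed
Reagents that add atoms: tert-butyl hydroperoxide, CC(C)(C)OO
Why: Sharpless asymmetric epoxidation with D-(−)-DIPT should epoxidise the primary C2 allylic alcohol under reagent control to the (1R,10R)-epoxide and at the same time resolve the secondary C6 alcohol kinetically, only the (S)-enantiomer of 12 being epoxidised quickly at the (E)-C7=C8 bond from the same reagent face to the erythro epoxy alcohol, while the C4=C5 bond with its cis substituent and the terminal vinyl stay inert; at most half of 12 can be converted.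

Step 9
Reactants: 13 (1R,2E)-3-[(TBSO)methyl]-1-[(2R,3R)-3-{[(2R,3R)-3-(hydroxymethyl)-2-methyloxiran-2-yl]methyl}oxiran-2-yl]penta-2,4-dien-1-ol
Product: 14 (2S,3R)-3-{[(2R,3R)-3-{(1R,2E)-1-hydroxy-3-[(TBSO)methyl]penta-2,4-dien-1-yl}oxiran-2-yl]methyl}-3-methyloxirane-2-carbaldehyde
Conditions: TEMPO (0.2 equiv), PhI(OAc)2 (1.1 equiv), CH2Cl2, 0 °C → rt
Reagents that add atoms: none
Why: Oxoammonium (TEMPO/PhI(OAc)2) oxidation should convert the primary epoxy alcohol into the aldehyde chemoselectively over the hindered secondary C6 alcohol and leaves epoxides and diene untouched.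

Step 10
Reactants: 14 (2S,3R)-3-{[(2R,3R)-3-{(1R,2E)-1-hydroxy-3-[(TBSO)methyl]penta-2,4-dien-1-yl}oxiran-2-yl]methyl}-3-methyloxirane-2-carbaldehyde
Product: 15 (1R,2E)-3-[(TBSO)methyl]-1-[(2R,3R)-3-{[(2R,3R)-3-ethenyl-2-methyloxiran-2-yl]methyl}oxiran-2-yl]penta-2,4-dien-1-ol
Conditions: Ph3PCH3Br (2.5 equiv), KN(SiMe3)2 (2.4 equiv), THF, −78 → −20 °C; cold NH4Cl quench
Reagents that add atoms: methyltriphenylphosphonium bromide, C[P+](c1ccccc1)(c1ccccc1)c1ccccc1.[Br-]
Why: Wittig methylenation of the 2,3-epoxy aldehyde should give the vinyl epoxide, one further equivalent of ylide being spent on the C6 hydroxyl and the low temperature keeping the resulting epoxy alkoxide from Payne rearrangement.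

Step 11
Reactants: 15 (1R,2E)-3-[(TBSO)methyl]-1-[(2R,3R)-3-{[(2R,3R)-3-ethenyl-2-methyloxiran-2-yl]methyl}oxiran-2-yl]penta-2,4-dien-1-ol
Product: 16 (1R,2E)-3-[(TBSO)methyl]-1-[(2S,3R)-3-{[(2R,3R)-3-ethenyl-2-methyloxiran-2-yl]methyl}oxiran-2-yl]penta-2,4-dien-1-yl prop-2-enoate
Conditions: acryloyl chloride (1.5 equiv), i-Pr2NEt (2.5 equiv), CH2Cl2, −40 → 0 °C
Reagents that add atoms: acryloyl chloride, C=CC(Cl)=O
Why: Esterification of the secondary alcohol with an acid chloride and a hindered amine base should install C11–C13 on O6 without disturbing either epoxide (the descriptor at C7 changes only because of CIP priorities).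

Step 12
Reactants: 16 (1R,2E)-3-[(TBSO)methyl]-1-[(2S,3R)-3-{[(2R,3R)-3-ethenyl-2-methyloxiran-2-yl]methyl}oxiran-2-yl]penta-2,4-dien-1-yl prop-2-enoate
Product: 19 (4R,5R)-5-{(1E)-2-[(TBSO)methyl]buta-1,3-dien-1-yl}-4-{(1R)-2-[(2R,3R)-3-ethenyl-2-methyloxiran-2-yl]-1-hydroxyethyl}-3-methylideneoxolan-2-one, via phosphonium enolate 17 (not isolated), via phosphonium alkoxide 18 (not isolated)
Conditions: PMe3 (1.0 equiv), t-BuOH/THF (1:1, 0.02 M), rt
Reagents that add atoms: none
Why: Proposed new method: PMe3 should add reversibly to the acrylate β-carbon C13 to give phosphonium enolate 17, whose α-carbon C11 opens the 7,8-epoxide at C7; proton transfer from C11 to the C8 alkoxide of 18 and E1cB loss of PMe3 then restore C11=C13, so the lactone, the exocyclic methylene and the free C8 hydroxyl arise in one operation. The closest known reaction types are the phosphine-mediated intramolecular Morita–Baylis–Hillman alkylation of enones by tethered epoxides and the proximal-carbon opening of 2,3-epoxy alcohol urethanes or imidates by a nucleophile carried on the carbinol oxygen; an acrylate tethered through its own ester oxygen has not been used in this way. The lactone ring (C11, C12, O6, C6, C7) closes in the 5-exo-tet mode, the breaking C7–O bond lying outside the new ring. The new stereocentre C7 is set by SN2 inversion of the Sharpless-derived epoxide, which with the 6R carbinol gives the trans H6/H7 lactone, while C8 keeps its configuration and emerges as the 8R alcohol. The step needs attack at C7 and not C8, secured by the five- versus six-membered transition state and the backside trajectory that the three-atom tether allows only at C7, and it needs the remote vinyl epoxide to stay intact, which the tether cannot reach; tert-butanol protonates the C8 alkoxide and so should suppress translactonisation to the 8,12-olide.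

Step 13
Reactants: 20 (2E)-but-2-enal (crotonaldehyde)
Product: 21 (2Z)-2-iodobut-2-enal
Conditions: I2 (1.5 equiv), K2CO3 (1.2 equiv), DMAP (0.2 equiv), THF/H2O (1:1), rt
Reagents that add atoms: iodine, II
Why: α-Iodination of an enal by amine conjugate addition, iodination of the enolate and elimination (Baylis–Hillman-type sequence) should give the (Z)-α-iodoenal with iodine cis to the methyl group.

Step 14
Reactants: 21 (2Z)-2-iodobut-2-enal
Product: 22 (2Z)-2-iodobut-2-en-1-ol
Conditions: NaBH4, CeCl3·7H2O, MeOH, 0 °C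
Reagents that add atoms: none
Why: Luche reduction should reduce the aldehyde in the 1,2 sense without touching the C–I bond or the alkene geometry.

Step 15
Reactants: 22 (2Z)-2-iodobut-2-en-1-ol
Product: 23 tert-butyl{[(2Z)-2-iodobut-2-en-1-yl]oxy}dimethylsilane
Conditions: TBSCl, imidazole, CH2Cl2, rt
Reagents that add atoms: tert-butyldimethylsilyl chloride, CC(C)(C)[Si](C)(C)Cl
Why: Silyl ether formation on the primary allylic alcohol is routine and gives the same protecting group as on C15, so one final deprotection serves both.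

Step 16
Reactants: 23 tert-butyl{[(2Z)-2-iodobut-2-en-1-yl]oxy}dimethylsilane
Product: 25 (2Z)-2-[(TBSO)methyl]but-2-enoic acid, via vinyllithium 24 (not isolated)
Conditions: t-BuLi (2.1 equiv), Et2O, −78 °C; CO2 (g), −78 °C → rt; aq. NaHSO4 to pH 3–4
Reagents that add atoms: carbon dioxide, O=C=O
Why: Iodine–lithium exchange at −78 °C should be faster than silyl migration or β-elimination and retains the alkene geometry, so carboxylation of the vinyllithium gives the acid with the methyl group cis to the carboxyl group.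

Step 17
Reactants: 19 (4R,5R)-5-{(1E)-2-[(TBSO)methyl]buta-1,3-dien-1-yl}-4-{(1R)-2-[(2R,3R)-3-ethenyl-2-methyloxiran-2-yl]-1-hydroxyethyl}-3-methylideneoxolan-2-one; 25 (2Z)-2-[(TBSO)methyl]but-2-enoic acid
Product: 27 (1R)-1-[(2R,3R)-2-{(1E)-2-[(TBSO)methyl]buta-1,3-dien-1-yl}-4-methylidene-5-oxooxolan-3-yl]-2-[(2R,3R)-3-ethenyl-2-methyloxiran-2-yl]ethyl (2Z)-2-[(TBSO)methyl]but-2-enoate, via mixed anhydride 26 (not isolated)
Conditions: 25, 2,4,6-trichlorobenzoyl chloride, Et3N, toluene, rt; filter; then 19, toluene, 60 °C (no DMAP)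
Reagents that add atoms: none
Why: Yamaguchi mixed-anhydride esterification run without a nucleophilic catalyst, the protocol suited to angelate-type (Z)-2-substituted but-2-enoates, should acylate the C8 alcohol with retention at C8 and avoid the conjugate addition–elimination path that would isomerise the side-chain alkene.

Step 18
Reactants: 27 (1R)-1-[(2R,3R)-2-{(1E)-2-[(TBSO)methyl]buta-1,3-dien-1-yl}-4-methylidene-5-oxooxolan-3-yl]-2-[(2R,3R)-3-ethenyl-2-methyloxiran-2-yl]ethyl (2Z)-2-[(TBSO)methyl]but-2-enoate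
Product: 28 (1R,6R,7R,8R,10R)-8-{(2Z)-2-[(TBSO)methyl]but-2-enoyloxy}-15-(TBSO)-1,10-epoxygermacra-2Z,4E,11(13)-trien-6,12-olide (bis-TBS ether of the target; C4=C5 ring-cis)
Conditions: second-generation Grubbs catalyst RuCl2(=CHPh)(PCy3)(H2IMes) (15 mol%), 1,4-benzoquinone (0.3 equiv), CH2Cl2 (1 mM), 40 °C
Reagents that add atoms: none
Why: Ring-closing metathesis between the vinyl epoxide and the terminal vinyl of the 2-substituted diene should close the ten-membered carbocycle at C2=C3 with loss of ethene, the trans-fused lactone pre-organising the two arms and the ring next to the cis C4=C5 bond favouring the (Z)-alkene, while the 1,1-disubstituted acceptor alkenes are inert to the catalyst.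

Step 19
Reactants: 28 bis-TBS ether of the target
Product: 29 (1R,6R,7R,8R,10R)-8-[(2Z)-2-(hydroxymethyl)but-2-enoyloxy]-15-hydroxy-1,10-epoxygermacra-2Z,4E,11(13)-trien-6,12-olide (target)
Conditions: Bu4NF, AcOH (1:1), THF, 0 °C → rt
Reagents that add atoms: none
Why: Buffered fluoride desilylation should remove both primary TBS ethers without the acid that would open the dienyl epoxide or the strong base that would attack the α-methylene lactone.

**Compound list**

1 | 3-methylbut-2-en-1-yl acetate (prenyl acetate) | CC(C)=CCOC(C)=O | starting material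
2 | (2E)-4-hydroxy-3-methylbut-2-en-1-yl acetate | CC(=O)OC/C=C(\C)CO | intermediate
3 | (2E)-4-bromo-3-methylbut-2-en-1-yl acetate | CC(=O)OC/C=C(\C)CBr | intermediate
4 | (2E)-3-(tributylstannyl)prop-2-en-1-ol | CCCC[Sn](CCCC)(CCCC)/C=C/CO | starting material
5 | (2E,5E)-7-hydroxy-3-methylhepta-2,5-dien-1-yl acetate | CC(=O)OC/C=C(\C)C/C=C/CO | intermediate
6 | (2E,5E)-3-methyl-7-oxohepta-2,5-dien-1-yl acetate | CC(=O)OC/C=C(\C)C/C=C/C=O | intermediate
7 | tert-butyldimethyl(prop-2-yn-1-yloxy)silane | C#CCO[Si](C)(C)C(C)(C)C | starting material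
8 | lithium 3-(TBSO)prop-1-yn-1-ide | [Li]C#CCO[Si](C)(C)C(C)(C)C | intermediate
9 | rac-(2E,5E)-10-(TBSO)-7-hydroxy-3-methyldeca-2,5-dien-8-yn-1-yl acetate | CC(=O)OC/C=C(\C)C/C=C/C(O)C#CCO[Si](C)(C)C(C)(C)C | intermediate
10 | cyclic alkenylalanate of 9 (five-membered O–Al–C4=C5–C6 ate complex, C2 alkoxide, disodium salt) | [Na+].[Na+].[O-]C/C=C(\C)C/C=C/C1O[Al-](OCCOC)(OCCOC)C(CO[Si](C)(C)C(C)(C)C)=C1 | intermediate
11 | rac-(2E,5E,8Z)-10-(TBSO)-9-iodo-3-methyldeca-2,5,8-triene-1,7-diol | OC/C=C(\C)C/C=C/C(O)/C=C(\I)CO[Si](C)(C)C(C)(C)C | intermediate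
12 | rac-(2E,5E,8E)-9-[(TBSO)methyl]-3-methylundeca-2,5,8,10-tetraene-1,7-diol | OC/C=C(\C)C/C=C/C(O)/C=C(\C=C)CO[Si](C)(C)C(C)(C)C | intermediate
13 | (1R,2E)-3-[(TBSO)methyl]-1-[(2R,3R)-3-{[(2R,3R)-3-(hydroxymethyl)-2-methyloxiran-2-yl]methyl}oxiran-2-yl]penta-2,4-dien-1-ol | OC[C@H]1O[C@]1(C)C[C@H]1O[C@@H]1[C@H](O)/C=C(\C=C)CO[Si](C)(C)C(C)(C)C | intermediate
14 | (2S,3R)-3-{[(2R,3R)-3-{(1R,2E)-1-hydroxy-3-[(TBSO)methyl]penta-2,4-dien-1-yl}oxiran-2-yl]methyl}-3-methyloxirane-2-carbaldehyde | O=C[C@H]1O[C@]1(C)C[C@H]1O[C@@H]1[C@H](O)/C=C(\C=C)CO[Si](C)(C)C(C)(C)C | intermediate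
15 | (1R,2E)-3-[(TBSO)methyl]-1-[(2R,3R)-3-{[(2R,3R)-3-ethenyl-2-methyloxiran-2-yl]methyl}oxiran-2-yl]penta-2,4-dien-1-ol | C=C[C@H]1O[C@]1(C)C[C@H]1O[C@@H]1[C@H](O)/C=C(\C=C)CO[Si](C)(C)C(C)(C)C | intermediate
16 | (1R,2E)-3-[(TBSO)methyl]-1-[(2S,3R)-3-{[(2R,3R)-3-ethenyl-2-methyloxiran-2-yl]methyl}oxiran-2-yl]penta-2,4-dien-1-yl prop-2-enoate | C=CC(=O)O[C@H](/C=C(\C=C)CO[Si](C)(C)C(C)(C)C)[C@H]1O[C@@H]1C[C@@]1(C)O[C@@H]1C=C | intermediate
17 | β-(trimethylphosphonio) ester enolate of 16 (zwitterion) | C[P+](C)(C)CC=C([O-])O[C@H](/C=C(\C=C)CO[Si](C)(C)C(C)(C)C)[C@H]1O[C@@H]1C[C@@]1(C)O[C@@H]1C=C | intermediate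
18 | 3-[(trimethylphosphonio)methyl] lactone C8-alkoxide (zwitterion) | C[P+](C)(C)CC1C(=O)O[C@H](/C=C(\C=C)CO[Si](C)(C)C(C)(C)C)[C@H]1[C@H]([O-])C[C@@]1(C)O[C@@H]1C=C | intermediate
19 | (4R,5R)-5-{(1E)-2-[(TBSO)methyl]buta-1,3-dien-1-yl}-4-{(1R)-2-[(2R,3R)-3-ethenyl-2-methyloxiran-2-yl]-1-hydroxyethyl}-3-methylideneoxolan-2-one | C=C1C(=O)O[C@H](/C=C(\C=C)CO[Si](C)(C)C(C)(C)C)[C@H]1[C@H](O)C[C@@]1(C)O[C@@H]1C=C | intermediate
20 | (2E)-but-2-enal (crotonaldehyde) | C/C=C/C=O | starting material
21 | (2Z)-2-iodobut-2-enal | C/C=C(\I)C=O | intermediate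
22 | (2Z)-2-iodobut-2-en-1-ol | C/C=C(\I)CO | intermediate
23 | tert-butyl{[(2Z)-2-iodobut-2-en-1-yl]oxy}dimethylsilane | C/C=C(\I)CO[Si](C)(C)C(C)(C)C | intermediate
24 | [(2E)-1-(TBSO)but-2-en-2-yl]lithium (geometry retained, Li cis to CH3) | C/C=C(\[Li])CO[Si](C)(C)C(C)(C)C | intermediate
25 | (2Z)-2-[(TBSO)methyl]but-2-enoic acid | C/C=C(\C(=O)O)CO[Si](C)(C)C(C)(C)C | intermediate
26 | (2Z)-2-[(TBSO)methyl]but-2-enoic 2,4,6-trichlorobenzoic anhydride | C/C=C(\C(=O)OC(=O)c1c(Cl)cc(Cl)cc1Cl)CO[Si](C)(C)C(C)(C)C | intermediate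
27 | (1R)-1-[(2R,3R)-2-{(1E)-2-[(TBSO)methyl]buta-1,3-dien-1-yl}-4-methylidene-5-oxooxolan-3-yl]-2-[(2R,3R)-3-ethenyl-2-methyloxiran-2-yl]ethyl (2Z)-2-[(TBSO)methyl]but-2-enoate | C=C1C(=O)O[C@H](/C=C(\C=C)CO[Si](C)(C)C(C)(C)C)[C@H]1[C@H](OC(=O)/C(=C\C)CO[Si](C)(C)C(C)(C)C)C[C@@]1(C)O[C@@H]1C=C | intermediate
28 | (1R,6R,7R,8R,10R)-8-{(2Z)-2-[(TBSO)methyl]but-2-enoyloxy}-15-(TBSO)-1,10-epoxygermacra-2Z,4E,11(13)-trien-6,12-olide | C=C1C(=O)O[C@@H]2/C=C(CO[Si](C)(C)C(C)(C)C)\C=C/[C@H]3O[C@]3(C)C[C@@H](OC(=O)/C(=C\C)CO[Si](C)(C)C(C)(C)C)[C@@H]12 | intermediate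
29 | (1R,6R,7R,8R,10R)-8-[(2Z)-2-(hydroxymethyl)but-2-enoyloxy]-15-hydroxy-1,10-epoxygermacra-2Z,4E,11(13)-trien-6,12-olide | C=C1C(=O)O[C@@H]2/C=C(CO)\C=C/[C@H]3O[C@]3(C)C[C@@H](OC(=O)/C(=C\C)CO)[C@@H]12 | target

**Step count and risks**

Total steps: 19. Longest linear sequence: 15 (steps 1–12 and 17–19); steps 13–16 make the side-chain acid.

Step 12 (proposed new method). The phosphonium enolate may be protonated, or may add to a second acrylate (Rauhut–Currier oligomerisation), faster than it reaches C7, because the ester has to leave its preferred s-trans conformation to close the ring; the C8 alkoxide may also translactonise before it is protonated. The fallback uses known chemistry and sets out from 15. DCC/DMAP esterification with diethylphosphonoacetic acid should give the (1R,2E)-dienyl (diethoxyphosphoryl)acetate F1. KOt-Bu in THF at 0 °C generates the stabilised carbanion, which opens the epoxide at C7 (5-exo-tet, inversion) to the α-(diethoxyphosphoryl) lactone F2. Horner–Wadsworth–Emmons methylenation of F2 with paraformaldehyde and K2CO3 then gives 19, where the route is rejoined.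

Step 18. Intermolecular metathesis may outrun closure of the ten-membered ring; the ruthenium carbene loaded on the C2 arm may be held back by chelation to the neighbouring C8 ester carbonyl; and (Z) control at C2=C3 may be incomplete. The fallback changes the order of ring closure and acylation and sets out from 19: ring-closing metathesis on the hydroxy lactone, which carries no ester at C8, should give the macrocyclic 8-hydroxy lactone F3. Acylation of F3 with 25 through 26, as in step 17, then gives 28, where the route is rejoined.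

Step 8. The rate difference between the two C6 enantiomers may be too small, or the fast product may be over-oxidised, which would erode the diastereo- and enantiopurity of 13; the resolution also caps the throughput at one half. The fallback sets C6 by a catalyst-controlled carbonyl reduction and sets out from 9. MnO2 oxidation gives the alkenyl alkynyl ketone F4. Corey–Bakshi–Shibata reduction ((S)-2-methyl-CBS-oxazaborolidine, catecholborane, −78 °C, the alkynyl group acting as the small substituent) should give the (7S)-carbinol F5. The conditions of steps 6 and 7 then give the (7S)-iodotrienediol F6 and the (7S)-tetraenediol F7. D-(−)-DIPT epoxidation of F7 is now a matched double epoxidation run to full conversion and gives 13, where the route is rejoined.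

**Further compounds**

F1 | step 12 | (1R,2E)-3-[(TBSO)methyl]-1-[(2S,3R)-3-{[(2R,3R)-3-ethenyl-2-methyloxiran-2-yl]methyl}oxiran-2-yl]penta-2,4-dien-1-yl (diethoxyphosphoryl)acetate | CCOP(=O)(OCC)CC(=O)O[C@H](/C=C(\C=C)CO[Si](C)(C)C(C)(C)C)[C@H]1O[C@@H]1C[C@@]1(C)O[C@@H]1C=C
F2 | step 12 | diethyl [(4R,5R)-5-{(1E)-2-[(TBSO)methyl]buta-1,3-dien-1-yl}-4-{(1R)-2-[(2R,3R)-3-ethenyl-2-methyloxiran-2-yl]-1-hydroxyethyl}-2-oxooxolan-3-yl]phosphonate (mixture at C3) | CCOP(=O)(OCC)C1C(=O)O[C@H](/C=C(\C=C)CO[Si](C)(C)C(C)(C)C)[C@H]1[C@H](O)C[C@@]1(C)O[C@@H]1C=C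
F3 | step 18 | (1R,6R,7R,8R,10R)-8-hydroxy-15-(TBSO)-1,10-epoxygermacra-2Z,4E,11(13)-trien-6,12-olide | C=C1C(=O)O[C@@H]2/C=C(CO[Si](C)(C)C(C)(C)C)\C=C/[C@H]3O[C@]3(C)C[C@@H](O)[C@@H]12
F4 | step 8 | (2E,5E)-10-(TBSO)-3-methyl-7-oxodeca-2,5-dien-8-yn-1-yl acetate | CC(=O)OC/C=C(\C)C/C=C/C(=O)C#CCO[Si](C)(C)C(C)(C)C
F5 | step 8 | (2E,5E,7S)-10-(TBSO)-7-hydroxy-3-methyldeca-2,5-dien-8-yn-1-yl acetate | CC(=O)OC/C=C(\C)C/C=C/[C@H](O)C#CCO[Si](C)(C)C(C)(C)C
F6 | step 8 | (2E,5E,7S,8Z)-10-(TBSO)-9-iodo-3-methyldeca-2,5,8-triene-1,7-diol | OC/C=C(\C)C/C=C/[C@H](O)/C=C(\I)CO[Si](C)(C)C(C)(C)C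
F7 | step 8 | (2E,5E,7S,8E)-9-[(TBSO)methyl]-3-methylundeca-2,5,8,10-tetraene-1,7-diol | OC/C=C(\C)C/C=C/[C@H](O)/C=C(\C=C)CO[Si](C)(C)C(C)(C)C
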